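**Retrosynthetic overview**
1. Target 13 ⇒ isoflavone 11: the labile C3 centre is set in the last step by hydride addition at C2 and enantioselective protonation at C3 (an isoflavone-reductase-like reduction) on the unprotected compound.
2. 11 ⇒ 6-iodo-5'-bromo isoflavone 10: both prenyl groups come from one double Stille coupling after the skeleton is complete; the free 5-OH directs iodine to C6.
3. Isoflavone 8 ⇒ chalcone 6: ring C, the only ring made, is closed by oxa-Michael addition to the flavanone, then an oxidative 2→3 aryl shift with trivalent iodine follows in the same flask (chalcone isomerase, then isoflavone synthase).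
4. 6 ⇒ symmetric 4-O-benzyl phloroacetophenone 2 + aldehyde 5 by Claisen–Schmidt condensation; the symmetry of 2 makes the ring closure unambiguous.

Assumption 1: 3-bromo-4,5-dihydroxybenzaldehyde is taken as a bought catalogue compound (it is also one demethylation away from 5-bromovanillin).
Assumption 2: the catalyst in step 8 is defined as the enantiomer that gives the (3S) product; the sense of induction is checked on the first run.

**Route**

Step 1
Reactants: 1 2,4,6-trihydroxyacetophenone
Product: 2 1-[4-(benzyloxy)-2,6-dihydroxyphenyl]ethan-1-one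
Conditions: BnBr (1.0 equiv), K2CO3 (1.1 equiv), DMF, 0 °C to rt
Reagents that add atoms: benzyl bromide BrCc1ccccc1
Why: Williamson ether synthesis in which the 4-OH, the most acidic hydroxyl and the one not engaged in a hydrogen bond to the ketone, is alkylated first by one equivalent of base and halide, leaving the symmetric 2,6-diol for ring closure and the later 5-OH.

Step 2
Reactants: 3 3-bromo-4,5-dihydroxybenzaldehyde
Product: 5 3-(benzyloxy)-5-bromo-4-methoxybenzaldehyde, via 3-bromo-5-hydroxy-4-methoxybenzaldehyde 4 (not isolated)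
Conditions: MeI (1.0 equiv), Li2CO3 (1.1 equiv), DMF, 40 °C; then BnBr (1.2 equiv), K2CO3 (2 equiv), 60 °C
Reagents that add atoms: iodomethane CI; benzyl bromide BrCc1ccccc1
Why: Two Williamson alkylations in one flask: the weak base Li2CO3 ionises only the 4-OH (para to the aldehyde, ortho to bromine), which takes the methyl group, and the stronger base then lets the remaining 5-OH be benzylated.

Step 3
Reactants: 2 1-[4-(benzyloxy)-2,6-dihydroxyphenyl]ethan-1-one; 5 3-(benzyloxy)-5-bromo-4-methoxybenzaldehyde
Product: 6 (E)-1-[4-(benzyloxy)-2,6-dihydroxyphenyl]-3-[3-(benzyloxy)-5-bromo-4-methoxyphenyl]prop-2-en-1-one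
Conditions: KOH (50% aq.), EtOH, rt, 48 h; then 1 M HCl to pH 5, 0 °C
Reagents that add atoms: none
Why: Claisen–Schmidt condensation in which the methyl ketone enolate adds to the non-enolisable aldehyde and E1cB loss of water gives the (E)-enone, the benzyl ethers and aryl bromide being inert to hydroxide (any chalcone that already closes to flavanone 7 on work-up is carried along, since step 4 passes through 7).

Step 4
Reactants: 6 (E)-1-[4-(benzyloxy)-2,6-dihydroxyphenyl]-3-[3-(benzyloxy)-5-bromo-4-methoxyphenyl]prop-2-en-1-one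
Product: 8 7-(benzyloxy)-3-[3-(benzyloxy)-5-bromo-4-methoxyphenyl]-5-hydroxy-4H-chromen-4-one, via racemic flavanone 7 (not isolated)
Conditions: TsOH·H2O (0.2 equiv), MeCN, 70 °C; then PhI(OH)OTs (1.2 equiv), reflux
Reagents that add atoms: none
Why: Acid-catalysed 6-endo oxa-Michael closure of ring C (chalcone isomerase mimic; the two ortho hydroxyls are equivalent, so only one flavanone can form) is followed by the hypervalent-iodine oxidative rearrangement of flavanones to isoflavones (isoflavone synthase mimic), in which the enol is iodinated at C3 by the trivalent iodine reagent, the aryl group shifts from C2 to C3 as PhI leaves with O1 stabilising the C2 cation, and loss of the C3 proton gives the isoflavone, so the C2 centre of racemic 7 disappears.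

Step 5
Reactants: 8 7-(benzyloxy)-3-[3-(benzyloxy)-5-bromo-4-methoxyphenyl]-5-hydroxy-4H-chromen-4-one
Product: 9 7-(benzyloxy)-3-[3-(benzyloxy)-5-bromo-4-methoxyphenyl]-5-hydroxy-6-iodo-4H-chromen-4-one
Conditions: BnMe3N+ ICl2− (1.05 equiv), CaCO3 (2 equiv), CH2Cl2/MeOH, rt
Reagents that add atoms: benzyltrimethylammonium dichloroiodate C[N+](C)(C)Cc1ccccc1.Cl[I-]Cl
Why: Electrophilic aromatic iodination in which, with O7 benzylated, the free chelated 5-OH directs the iodine to its ortho position C6 (the usual selectivity of 5-hydroxy-7-alkoxychromones), while CaCO3 takes up the HCl so that the iodination is not reversed and the aryl ethers of ring B stay untouched.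

Step 6
Reactants: 9 7-(benzyloxy)-3-[3-(benzyloxy)-5-bromo-4-methoxyphenyl]-5-hydroxy-6-iodo-4H-chromen-4-one
Product: 10 3-(3-bromo-5-hydroxy-4-methoxyphenyl)-5,7-dihydroxy-6-iodo-4H-chromen-4-one
Conditions: BCl3 (5 equiv), C6HMe5 (6 equiv), CH2Cl2, −78 °C; MeOH quench at −78 °C
Reagents that add atoms: none
Why: Lewis-acid cleavage of aryl benzyl ethers with pentamethylbenzene as a non-basic benzyl cation trap, which at −78 °C leaves the aryl methyl ether, the aryl iodide and the aryl bromide alone and is placed here because no acid-sensitive prenyl group is present yet.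

Step 7
Reactants: 10 3-(3-bromo-5-hydroxy-4-methoxyphenyl)-5,7-dihydroxy-6-iodo-4H-chromen-4-one
Product: 11 5,7-dihydroxy-3-[3-hydroxy-4-methoxy-5-(3-methylbut-2-en-1-yl)phenyl]-6-(3-methylbut-2-en-1-yl)-4H-chromen-4-one
Conditions: Bu3SnCH2CH=CMe2 (3 equiv), Pd(PPh3)4 (10 mol%), DMF, 95 °C
Reagents that add atoms: tributyl(3-methylbut-2-en-1-yl)stannane CCCC[Sn](CCCC)(CCCC)CC=C(C)C
Why: Twofold Migita–Kosugi–Stille coupling under neutral conditions that tolerate the three free phenols, in which zerovalent palladium adds to the C–I and C–Br bonds, the prenylstannane transmetallates and reductive elimination at the unsubstituted allyl terminus gives the two linear prenyl groups.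

Step 8
Reactants: 11 5,7-dihydroxy-3-[3-hydroxy-4-methoxy-5-(3-methylbut-2-en-1-yl)phenyl]-6-(3-methylbut-2-en-1-yl)-4H-chromen-4-one
Product: 13 (3S)-5,7-dihydroxy-3-[3-hydroxy-4-methoxy-5-(3-methylbut-2-en-1-yl)phenyl]-6-(3-methylbut-2-en-1-yl)-2,3-dihydro-4H-chromen-4-one, via enol 12 (not isolated)
Conditions: Hantzsch ester (diethyl 2,6-dimethyl-1,4-dihydropyridine-3,5-dicarboxylate, 1.3 equiv), [3,3'-(2,4,6-iPr3C6H2)2-BINOL]P(O)NHSO2CF3 (10 mol%, the enantiomer that gives 3S), CHCl3, 4 Å MS, 25 °C, dark
Reagents that add atoms: none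
Why: Proposed new method: the strong chiral Brønsted acid protonates the chromone carbonyl of 11 to a 4-hydroxybenzopyrylium ion held by the chiral anion, the Hantzsch ester (an NADPH stand-in) delivers hydride to C2, and the enol 12 so formed is protonated at C3 by the chiral acid within the hydrogen-bonded pair, which sets the (3S) centre under base-free conditions that should leave the prenyl alkenes and the chelated ketone alone and not epimerise the product; the closest known reaction types are chiral phosphoric acid/Hantzsch ester transfer hydrogenation of 3-substituted quinolines, where the stereocentre likewise comes from protonation after 1,4-hydride transfer, and chiral N-triflyl phosphoramide-catalysed enantioselective protonation of enols and silyl enol ethers of 2-aryl cyclic ketones.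

**Compound list**
1 | 2,4,6-trihydroxyacetophenone | CC(=O)c1c(O)cc(O)cc1O | starting material
2 | 1-[4-(benzyloxy)-2,6-dihydroxyphenyl]ethan-1-one | CC(=O)c1c(O)cc(OCc2ccccc2)cc1O | intermediate
3 | 3-bromo-4,5-dihydroxybenzaldehyde | O=Cc1cc(O)c(O)c(Br)c1 | starting material
4 | 3-bromo-5-hydroxy-4-methoxybenzaldehyde (not isolated) | COc1c(O)cc(C=O)cc1Br | intermediate
5 | 3-(benzyloxy)-5-bromo-4-methoxybenzaldehyde | COc1c(OCc2ccccc2)cc(C=O)cc1Br | intermediate
6 | (E)-1-[4-(benzyloxy)-2,6-dihydroxyphenyl]-3-[3-(benzyloxy)-5-bromo-4-methoxyphenyl]prop-2-en-1-one | COc1c(OCc2ccccc2)cc(/C=C/C(=O)c2c(O)cc(OCc3ccccc3)cc2O)cc1Br | intermediate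
7 | 7-(benzyloxy)-2-[3-(benzyloxy)-5-bromo-4-methoxyphenyl]-5-hydroxy-2,3-dihydro-4H-chromen-4-one, racemic at C2 (not isolated) | COc1c(OCc2ccccc2)cc(C2CC(=O)c3c(O)cc(OCc4ccccc4)cc3O2)cc1Br | intermediate
8 | 7-(benzyloxy)-3-[3-(benzyloxy)-5-bromo-4-methoxyphenyl]-5-hydroxy-4H-chromen-4-one | COc1c(OCc2ccccc2)cc(-c2coc3cc(OCc4ccccc4)cc(O)c3c2=O)cc1Br | intermediate
9 | 7-(benzyloxy)-3-[3-(benzyloxy)-5-bromo-4-methoxyphenyl]-5-hydroxy-6-iodo-4H-chromen-4-one | COc1c(OCc2ccccc2)cc(-c2coc3cc(OCc4ccccc4)c(I)c(O)c3c2=O)cc1Br | intermediate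
10 | 3-(3-bromo-5-hydroxy-4-methoxyphenyl)-5,7-dihydroxy-6-iodo-4H-chromen-4-one | COc1c(O)cc(-c2coc3cc(O)c(I)c(O)c3c2=O)cc1Br | intermediate
11 | 5,7-dihydroxy-3-[3-hydroxy-4-methoxy-5-(3-methylbut-2-en-1-yl)phenyl]-6-(3-methylbut-2-en-1-yl)-4H-chromen-4-one | COc1c(O)cc(-c2coc3cc(O)c(CC=C(C)C)c(O)c3c2=O)cc1CC=C(C)C | intermediate
12 | 3-[3-hydroxy-4-methoxy-5-(3-methylbut-2-en-1-yl)phenyl]-6-(3-methylbut-2-en-1-yl)-2H-chromene-4,5,7-triol, the enol (not isolated) | COc1c(O)cc(C2=C(O)c3c(O)c(CC=C(C)C)c(O)cc3OC2)cc1CC=C(C)C | intermediate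
13 | (3S)-5,7-dihydroxy-3-[3-hydroxy-4-methoxy-5-(3-methylbut-2-en-1-yl)phenyl]-6-(3-methylbut-2-en-1-yl)-2,3-dihydro-4H-chromen-4-one | COc1c(O)cc([C@H]2COc3cc(O)c(CC=C(C)C)c(O)c3C2=O)cc1CC=C(C)C | target

**Step count and risks**
Total steps: 8. Longest linear sequence: 7 steps (1 → 2 → 6 → 8 → 9 → 10 → 11 → 13; the branch from 3 is equally long).

Steps most likely to fail:

Step 8. The benzopyrylium ion of a 5,7-dihydroxychromone may accept hydride only slowly, achiral proton donors (the phenols, the pyridinium by-product) may erode the ee, and the strong acid may cyclise a prenyl group onto a neighbouring phenol. Fallback, setting out from 11 and coming back at 13: 11 is treated with Li[HB(s-Bu)3] (4.5 equiv, THF, −78 °C; three equivalents are used up by the phenols, the fourth adds 1,4) and the enolate and phenoxides are quenched with Me3SiCl/Et3N to give 3-[4-methoxy-3-(3-methylbut-2-en-1-yl)-5-(trimethylsilyloxy)phenyl]-6-(3-methylbut-2-en-1-yl)-4,5,7-tris(trimethylsilyloxy)-2H-chromene F1. This silyl enol ether is protonated enantioselectively with PhOH (1.1 equiv) and 5 mol% of the antipode of [3,3'-(2,4,6-iPr3C6H2)2-BINOL]P(S)NHSO2CF3 that gives (3S), in toluene at rt. The aryl silyl ethers are then removed with citric acid in MeOH at 0 °C to give 13. Both stages are known reaction types (1,4-reduction of hydroxyisoflavones with this hydride; Brønsted-acid-catalysed protonation of silyl enol ethers of 2-aryl cycloalkanones).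

Step 4. The migrating aryl group has its 4-methoxy donor flanked by Br and OBn, so dehydrogenation to the flavone may compete with the aryl shift, and the oxidant may attack the electron-rich ring A with its free 5-OH. Fallback, setting out from 6 and coming back at 8: the aryl shift is done on the open-chain enone before ring closure. Chalcone 6 with Tl(NO3)3·3H2O (1.1 equiv) in MeOH/HC(OMe)3 at rt undergoes oxythallation by trivalent thallium and 1,2-aryl migration to racemic 1-[4-(benzyloxy)-2,6-dihydroxyphenyl]-2-[3-(benzyloxy)-5-bromo-4-methoxyphenyl]-3,3-dimethoxypropan-1-one F2. Warming F2 in 10% HCl/MeOH at 50 °C closes ring C by attack of an ortho hydroxyl on the acetal carbon, and loss of methanol gives 8; no flavanone is involved, so no flavone can form.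

Step 7. A double coupling on an unprotected triphenol can suffer protodehalogenation at the electron-rich C6 iodide, and the prenylstannane can deliver some branched (1,1-dimethylallyl) product. Fallback, setting out from 10 and coming back at 11: 10 is coupled twice with Bu3SnCH2CH=CH2 (Pd(PPh3)4, DMF, 90 °C), which has no regiochemical ambiguity, to give 5,7-dihydroxy-3-[3-hydroxy-4-methoxy-5-(prop-2-en-1-yl)phenyl]-6-(prop-2-en-1-yl)-4H-chromen-4-one F3. Double olefin cross-metathesis of F3 with excess 2-methylbut-2-ene and the second-generation Grubbs catalyst RuCl2(=CHPh)(PCy3)(H2IMes) in CH2Cl2 at 40 °C converts both allyl groups into prenyl groups and gives 11.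

**Further compounds**
F1 | step 8 | 3-[4-methoxy-3-(3-methylbut-2-en-1-yl)-5-(trimethylsilyloxy)phenyl]-6-(3-methylbut-2-en-1-yl)-4,5,7-tris(trimethylsilyloxy)-2H-chromene | COc1c(O[Si](C)(C)C)cc(C2=C(O[Si](C)(C)C)c3c(O[Si](C)(C)C)c(CC=C(C)C)c(O[Si](C)(C)C)cc3OC2)cc1CC=C(C)C
F2 | step 4 | 1-[4-(benzyloxy)-2,6-dihydroxyphenyl]-2-[3-(benzyloxy)-5-bromo-4-methoxyphenyl]-3,3-dimethoxypropan-1-one (racemic) | COC(OC)C(C(=O)c1c(O)cc(OCc2ccccc2)cc1O)c1cc(OCc2ccccc2)c(OC)c(Br)c1
F3 | step 7 | 5,7-dihydroxy-3-[3-hydroxy-4-methoxy-5-(prop-2-en-1-yl)phenyl]-6-(prop-2-en-1-yl)-4H-chromen-4-one | COc1c(O)cc(-c2coc3cc(O)c(CC=C)c(O)c3c2=O)cc1CC=C
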